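The data stem from a simulated flask for an exercise; the scatter is artificial.

I start from amounts, in fractions of the starting material charged. Taking one capture agent to one trapped intermediate, I call the capture agent charged over the starting material charged the trap ceiling: 0.926% on Thursday's, and 7.41% on Tuesday's.

| setting | blue | grey | Thursday's | Wednesday's | Saturday's | Tuesday's |
|---|---|---|---|---|---|---|
| starting material | 0.54 M | 0.27 M | 0.54 M | 0.54 M | 0.54 M | 0.54 M |
| protic impurity | 0.16 M | 0.108 M | 0.108 M | 0.108 M | 0.108 M | 0.108 M |
| capture agent | 0.0050 M | 0.0050 M | 0.00500 M | 0.0100 M | 0.0200 M | 0.0400 M |
| remark | run made earlier | run made earlier |  |  |  |  |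
| time |  |  | 80 min | 80 min | 80 min | 80 min |

| run | time / min | target / % | side product / % |
|---|---|---|---|
| blue | 4.00 | 0.7 | 0.1 |
| blue | 6.00 | 0 | 0 |
| blue | 8.00 | 0.3 | 0 |
| blue | 15.0 | 0 | 0.3 |
| blue | 20.0 | 0 | 0.3 |
| blue | 30.0 | 0.1 | 1.5 |
| blue | 50.0 | 1.1 | 3.8 |
| grey | 4.00 | 0.1 | 0.2 |
| grey | 6.00 | 0 | 0 |
| grey | 8.00 | 0.3 | 0.2 |
| grey | 15.0 | 0.1 | 0 |
| grey | 20.0 | 0 | 0.8 |
| grey | 30.0 | 0.5 | 0.7 |
| grey | 50.0 | 1.0 | 1.9 |

(standard deviation of a reading: 0.3 percentage points)

- percent here means starting material units held: one side product counts as two
- "hardly changes" means that all values lie within two and a half points (for a concentration: within two and a half percent of the largest)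
- no earlier run changes the charge of capture agent; that part of a forecast is a guess

- share of target in all that became target or side product or trapped intermediate for Thursday's, Wednesday's, Saturday's, Tuesday's, in this order
- the shape of the row from first to last (rises all the way / falls, then rises / hardly changes / falls all the way / rises, then falls)

The readings show no trapped intermediate, so I begin with the two products they do show. At 50.0 min, target is 22.4% of target plus side product in the blue run and 34.5% in the grey run. The side product readings there, 3.8% and 1.9%, lie 1.9 percentage points apart against a scatter of 0.3 points, and the two runs differ in both charges, so the grey run is no repeat of the blue run; I don't average them, and I keep the blue share, since Thursday's charges the blue run's starting material.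

Thursday's has the blue run's starting material, so I extend the blue sum of the two products as the square of time, the growth its last two readings show. That gives 12.5% at 80 min, of which target is 2.82%.

Now I freeze both products along the row and let only the trapped amount change. But no earlier run varies the capture agent, so the spent fraction of the ceiling is a guess, and I put it at 0.5. My row then falls from 21.6% on Thursday's to 17.3% on Tuesday's.

The forecast gives 24%, 22%, 18% and 11%, so its row falls all the way, on the ground that “More capture agent diverts more flow, so the row falls”, and its last point lies below mine.

The flasks give 29.9%, 28.3%, 25.6% and 21.4%, so the row falls all the way.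

    starting material → intermediate A (k = 5.30 × 10⁻⁴ /s)
    intermediate A → intermediate B (k = 4.40 × 10⁻⁴ /s)
    intermediate B → target (k = 2.10 × 10⁻⁵ /s)
    starting material + protic impurity → quenched substrate (k = 4.60 × 10⁻⁴ /M/s)
    starting material + intermediate B → side product (k = 2.40 × 10⁻⁴ /M/s)
    intermediate A + capture agent → trapped intermediate (k = 0.00110 /M/s)

At 80.0 min, Thursday's holds 0.529% trapped intermediate, 57.1% of its ceiling, and Tuesday's holds 4.13%, 55.7% of its ceiling. Of its own charge, Thursday's keeps 43% capture agent and Tuesday's keeps 44%, as in a pseudo-first-order loss of capture agent. Tuesday's share stands at 21.4% mainly because the reading comes early: intermediate B still holds 54.7%, and with the early reading taken away and Tuesday's flask read at 800 min instead, the share is 79.8%.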